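The core is numbered O1, C2 (bearing ring B), C3 (bearing CH2OH), C4 (bearing OH and the ring A benzyl group), C5. The benzylic carbon on C4 and the hydroxymethyl carbon on C3 lie on the same face. One ether oxygen can therefore link them in a cis-fused 3,7-dioxabicyclo[3.3.0]octane, and the C4–CH2Ar bond can be made inside that temporary ring.
Retrosynthetic cuts, in order: both ArO–Bn bonds; C7''–C8'' (glycolate aldol); the ring B O–C8'' bond (phenol alkylation); re-closure of the ring A benzylic carbon onto the C3 arm oxygen; C4–C(benzylic) (Norrish–Yang); O1–C5 (epoxide opening); the arm O–CH2(ring A) bond; C2–C3 (crotonate aldol).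
Forward order: the acyclic C2–C5 chain comes first, then the tetrahydrofuran ring (O1–C5), then the second ring by light. Ionic hydrogenation reopens that ring at the ring A benzylic C–O bond. The ring B phenol is then freed and extended by alkylation, aldol and reduction to the guaiacylglycerol chain (C7'', C8'', C9'', ring C).
Stereochemistry: C2 (S) and C3 (R) come from an Evans syn aldol of the N-crotonyl (S)-oxazolidinone. Its vinyl group becomes C4–C5 and its imide carbon becomes the C3 arm, so ring B and the arm are trans from the start and no base equilibration of a β-alkoxy ketone is needed. C4 (S) is fixed by the tether anchored on C3. C7'' (R) and C8'' (R), the threo pair, come from a second Evans syn aldol with the same (S) auxiliary.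
Protecting groups: a mesylate on ring B (electron-poor, tolerant of acid and light) differentiates the two benzylic ethers of the bicycle. Benzyl ethers mask the ring A and ring C phenols to the end.

Key step: step 10

Assumption: the oxirane carbon, the C4 carbinol made from it and the ring A benzylic carbon of the photoproduct may each form as epimer mixtures. All three centres are destroyed later, so mixtures are carried on and the photoproduct is drawn as the expected exo-aryl isomer.

Step 1
Reactants: 1 vanillin
Product: 2 4-formyl-2-methoxyphenyl methanesulfonate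
Conditions: MsCl, Et3N, CH2Cl2, 0 °C
Reagents that add atoms: methanesulfonyl chloride, CS(=O)(=O)Cl
Why: O-Sulfonylation of the phenol is fast with amine base, and the mesylate makes ring B electron-poor, which later keeps the C2–O1 benzylic bond closed towards Lewis acid, while tolerating boron enolates, hydride, peracid, alkoxide and filtered light.

Step 2
Reactants: 3 (S)-4-benzyl-2-oxazolidinone
Product: 4 (S)-4-benzyl-3-[(E)-but-2-enoyl]oxazolidin-2-one
Conditions: crotonic anhydride, LiCl, Et3N, THF, −20 °C → rt
Reagents that add atoms: (E)-but-2-enoic anhydride, C/C=C/C(=O)OC(=O)/C=C/C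
Why: LiCl/Et3N-promoted N-acylation of an oxazolidinone by a symmetrical anhydride needs no strong base, so the crotonyl unit should escape conjugate addition and polymerisation.

Step 3
Reactants: 4 (S)-4-benzyl-3-[(E)-but-2-enoyl]oxazolidin-2-one; 2 4-formyl-2-methoxyphenyl methanesulfonate
Product: 7 (S)-4-benzyl-3-{(2S)-2-[(S)-hydroxy(3-methoxy-4-mesyloxyphenyl)methyl]but-3-enoyl}oxazolidin-2-one, via boron dienolate 5 (not isolated), via boron aldolate 6 (not isolated)
Conditions: Bu2BOTf, Et3N, CH2Cl2, −78 → 0 °C; 2, −78 → 0 °C; pH 7 buffer, MeOH, 30% H2O2, 0 °C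
Reagents that add atoms: dibutylboron triflate, CCCCB(CCCC)OS(=O)(=O)C(F)(F)F (boron and butyl groups stay only in 5 and 6)
Why: In this Evans syn aldol of a crotonate imide, soft enolisation removes a γ-hydrogen to give the (Z)-boron dienolate, which reacts at its α-carbon through a Zimmerman–Traxler chair on the face away from the auxiliary benzyl group, setting the carbinol (future C2, S) and the α-centre (future C3) with vinyl and hydroxyl syn, which is the 2,3-trans relation of the later ring.

Step 4
Reactants: 7 syn aldol imide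
Product: 8 (1S,2R)-1-(3-methoxy-4-mesyloxyphenyl)-2-vinylpropane-1,3-diol
Conditions: LiBH4, MeOH (1 equiv), THF, 0 °C; aq. work-up
Reagents that add atoms: none
Why: Reductive removal of the auxiliary with LiBH4 attacks only the exocyclic imide carbonyl, turns it into the C3 hydroxymethyl arm and leaves the alkene, the mesylate and both stereocentres untouched.

Step 5
Reactants: 9 4-benzyloxy-3-methoxybenzyl alcohol
Product: 10 4-benzyloxy-3-methoxybenzyl chloride
Conditions: SOCl2, CH2Cl2, 0 °C
Reagents that add atoms: thionyl chloride, O=S(Cl)Cl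
Why: Deoxychlorination of an electron-rich benzylic alcohol through its chlorosulfite is rapid at 0 °C and spares the aryl benzyl ether.

Step 6
Reactants: 8 (1S,2R)-1-(3-methoxy-4-mesyloxyphenyl)-2-vinylpropane-1,3-diol; 10 4-benzyloxy-3-methoxybenzyl chloride
Product: 12 (1S,2R)-2-{[(4-benzyloxy-3-methoxybenzyl)oxy]methyl}-1-(3-methoxy-4-mesyloxyphenyl)but-3-en-1-ol, via stannylene acetal 11 (not isolated)
Conditions: Bu2SnO, toluene, reflux (Dean–Stark); then 10, cat. Bu4NI, 80 °C; aq. work-up
Reagents that add atoms: dibutyltin oxide, CCCC[Sn](=O)CCCC (tin and butyl groups stay only in 11)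
Why: In this stannylene-acetal-mediated Williamson etherification the six-membered dibutylstannylene acetal activates the less hindered primary oxygen, so the benzylic chloride is taken up there and the secondary carbinol stays free.

Step 7
Reactants: 12 homoallylic alcohol ether
Product: 13 oxirane from the vinyl group of 12 (other two centres as in 12; both epimers at the oxirane CH)
Conditions: mCPBA, CH2Cl2, 0 °C → rt
Reagents that add atoms: 3-chloroperoxybenzoic acid, OOC(=O)c1cccc(Cl)c1
Why: Prilezhaev epoxidation touches the only alkene, and the configuration of the new oxirane carbon (future C4) does not matter because step 9 converts it into a carbonyl carbon.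

Step 8
Reactants: 13 epoxy alcohol
Product: 14 2,3-trans-3-{[(4-benzyloxy-3-methoxybenzyl)oxy]methyl}-2-(3-methoxy-4-mesyloxyphenyl)tetrahydrofuran-4-ol (2S; both C4 epimers)
Conditions: cat. KOt-Bu, t-BuOH–THF, rt → 40 °C
Reagents that add atoms: none
Why: In this base-induced intramolecular epoxide opening the benzylic alkoxide attacks the unsubstituted oxirane carbon C5 (5-endo opening, the mode by which 5,6-anhydro sugars give 3,6-anhydro sugars) rather than building a strained four-membered ring, and under basic conditions the neutral ether oxygen of the C3 arm cannot compete for C5.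

Step 9
Reactants: 14 tetrahydrofuran-4-ol
Product: 15 (2S,3R)-3-{[(4-benzyloxy-3-methoxybenzyl)oxy]methyl}-2-(3-methoxy-4-mesyloxyphenyl)tetrahydrofuran-4-one
Conditions: Dess–Martin periodinane, CH2Cl2, 0 °C → rt
Reagents that add atoms: none
Why: Dess–Martin oxidation runs without base, so the β-alkoxy ketone should neither eliminate nor epimerise, both C4 epimers converge, and C3 keeps its trans (also thermodynamically preferred) setting.

Step 10
Reactants: 15 (2S,3R)-3-{[(4-benzyloxy-3-methoxybenzyl)oxy]methyl}-2-(3-methoxy-4-mesyloxyphenyl)tetrahydrofuran-4-one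
Product: 17 (1S,2R,5R,6S)-2-(4-benzyloxy-3-methoxyphenyl)-6-(3-methoxy-4-mesyloxyphenyl)-3,7-dioxabicyclo[3.3.0]octan-1-ol, via 1,5-biradical 16 (not isolated)
Conditions: hν (medium-pressure Hg lamp, Pyrex filter, λ > 300 nm), degassed benzene, high dilution, ca. 15 °C
Reagents that add atoms: none
Why: Excitation of the C4 carbonyl to its n,π* state is followed by 1,6-hydrogen transfer from the ring A OCH2 group (seven atoms in the cyclic array; the γ atom of this chain is the ether oxygen, so no shorter transfer is available), and the two radical centres of 16 then couple to form the C4–C(benzylic) bond. The closest known reaction type is the Norrish–Yang photocyclisation of β-alkoxy ketones to 3-hydroxytetrahydrofurans, which has served for bridgehead-hydroxylated furofuran lignans. The new five-membered ring (C4, C3, arm CH2, O, benzylic CH) closes by recombination of the termini of a 1,5-biradical. C4 is controlled by the three-atom tether anchored on C3: two fused five-membered rings can only be joined cis, so the new carbon lands on the face of the arm and the hydroxyl on the face of ring B. The benzylic centre should follow the preference of ring A for the convex (exo) side during closure, and either epimer serves because step 11 deletes this centre. The step needs hydrogen transfer to outrun α-cleavage of the cyclic ketone and needs light to reach only the carbonyl, which the weak C–H bond (benzylic and next to oxygen) held close by the short tether and the Pyrex cut-off (aryl mesylate and benzyl ethers transparent) should secure.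

Step 11
Reactants: 17 bridgehead-hydroxy dioxabicyclooctane
Product: 18 (2S,3R,4S)-4-(4-benzyloxy-3-methoxybenzyl)-3-(hydroxymethyl)-2-(3-methoxy-4-mesyloxyphenyl)tetrahydrofuran-4-ol
Conditions: Et3SiH, BF3·OEt2, CH2Cl2, −78 → −30 °C; aq. NaHCO3 work-up
Reagents that add atoms: none
Why: In this ionic hydrogenation of a benzylic ether, BF3 opens only the C–O bond whose cation is stabilised by the para benzyloxy group of ring A and excess Et3SiH traps that cation, while the mesylate-deactivated ring B benzylic ether, the aryl benzyl ether and the C4 hydroxyl remain, so the transient benzylic stereocentre vanishes and the CH2OH arm is released.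

Step 12
Reactants: 18 diol
Product: 19 bis(triethylsilyl) ether of 18 (C4–OTES and CH2OTES)
Conditions: TESOTf, 2,6-lutidine, CH2Cl2, 0 °C → rt
Reagents that add atoms: triethylsilyl triflate, CC[Si](CC)(CC)OS(=O)(=O)C(F)(F)F
Why: A silyl triflate with a hindered pyridine base silylates primary and tertiary hydroxyl groups alike, which removes all acidic protons before the amide-base and boron-enolate steps.

Step 13
Reactants: 19 bis-TES mesylate
Product: 20 ring B phenol (bis-TES ether of ring A O-benzyl olivil)
Conditions: LDA (commercial solution), THF, −78 → 0 °C; AcOH quench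
Reagents that add atoms: none
Why: In this base-induced cleavage of an aryl mesylate, LDA deprotonates the S-methyl group and the anion expels the phenoxide (E1cB through sulfene) at low temperature, where silyl ethers, benzyl ethers and the C2–O1 bond next to the new phenoxide are inert.

Step 14
Reactants: 3 (S)-4-benzyl-2-oxazolidinone
Product: 22 (S)-4-benzyl-3-(bromoacetyl)oxazolidin-2-one, via lithium oxazolidinide 21 (not isolated)
Conditions: n-BuLi, THF, −78 °C; BrCH2COBr, −78 → 0 °C
Reagents that add atoms: n-butyllithium, [Li]CCCC (lithium stays only in 21); bromoacetyl bromide, O=C(Br)CBr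
Why: N-Acylation of the lithiated oxazolidinone by the acid bromide is much faster at −78 °C than displacement of the α-bromide.

Step 15
Reactants: 20 ring B phenol; 22 (S)-4-benzyl-3-(bromoacetyl)oxazolidin-2-one
Product: 23 ring B aryloxyacetyl imide (ArO–CH2–CO–oxazolidinone, bis-TES)
Conditions: K2CO3, acetone, rt
Reagents that add atoms: none
Why: In this Williamson ether synthesis the potassium phenoxide displaces the activated α-bromide at room temperature faster than it attacks the imide carbonyl.

Step 16
Reactants: 23 aryloxyacetyl imide; 24 4-benzyloxy-3-methoxybenzaldehyde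
Product: 27 syn aldol imide with acyl chain (2S,3R)-2-aryloxy-3-(4-benzyloxy-3-methoxyphenyl)-3-hydroxypropanoyl, via boron enolate 25 (not isolated), via boron aldolate 26 (not isolated)
Conditions: Bu2BOTf, Et3N, CH2Cl2, −78 → 0 °C; 24, −78 → 0 °C; pH 7 buffer, MeOH, 30% H2O2, 0 °C
Reagents that add atoms: dibutylboron triflate, CCCCB(CCCC)OS(=O)(=O)C(F)(F)F (boron and butyl groups stay only in 25 and 26)
Why: In this Evans syn glycolate aldol the (Z)-boron enolate of the aryloxyacetyl imide adds to the aldehyde through a Zimmerman–Traxler chair on the face away from the auxiliary benzyl group, which sets C8'' and C7'' syn in the sense that becomes 7''R,8''R after reduction.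

Step 17
Reactants: 27 syn aldol imide
Product: 28 (7''R,8''R)-1,3-diol (bis-TES, ring A and ring C O-benzyl)
Conditions: LiBH4, MeOH (1 equiv), THF, 0 °C; aq. work-up
Reagents that add atoms: none
Why: Reductive cleavage of the N-acyl oxazolidinone with LiBH4 gives the primary C9'' alcohol without touching C7'' or C8'' and turns the syn aldol into the threo glycerol unit.

Step 18
Reactants: 28 bis-TES diol
Product: 29 ring A, ring C di-O-benzyl ether of the target (four free alcohols)
Conditions: TBAF (1 M, wet THF), 0 °C → rt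
Reagents that add atoms: none
Why: Fluoride-induced desilylation is driven by the Si–F bond and is run while all three phenol oxygens are still alkylated, so no base-labile p-hydroxybenzylic unit is exposed.

Step 19
Reactants: 29 di-O-benzyl ether
Product: 30 target CNP0391650.2
Conditions: H2 (1 atm), 10% Pd/C, EtOAc–EtOH, rt
Reagents that add atoms: none
Why: Catalytic hydrogenolysis of aryl benzyl ethers over Pd/C under neutral conditions is much faster than cleavage of the secondary benzylic alcohol or the cyclic benzylic ether, so stopping after uptake of two equivalents of H2 should give the target with all five stereocentres intact.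

Compound list
1 | vanillin | COc1cc(C=O)ccc1O | starting material
2 | 4-formyl-2-methoxyphenyl methanesulfonate | COc1cc(C=O)ccc1OS(C)(=O)=O | intermediate
3 | (S)-4-benzyl-2-oxazolidinone | O=C1N[C@@H](Cc2ccccc2)CO1 | starting material
4 | (S)-4-benzyl-3-[(E)-but-2-enoyl]oxazolidin-2-one | C/C=C/C(=O)N1[C@@H](Cc2ccccc2)COC1=O | intermediate
5 | (Z)-dibutylboron dienolate of 4 | CCCCB(CCCC)O/C(=C\C=C)N1[C@@H](Cc2ccccc2)COC1=O | intermediate
6 | dibutylboron aldolate of 7 | O=C([C@@H](C=C)[C@H](OB(CCCC)CCCC)c1ccc(OS(C)(=O)=O)c(OC)c1)N1[C@@H](Cc2ccccc2)COC1=O | intermediate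
7 | (S)-4-benzyl-3-{(2S)-2-[(S)-hydroxy(3-methoxy-4-mesyloxyphenyl)methyl]but-3-enoyl}oxazolidin-2-one | O=C([C@@H](C=C)[C@H](O)c1ccc(OS(C)(=O)=O)c(OC)c1)N1[C@@H](Cc2ccccc2)COC1=O | intermediate
8 | (1S,2R)-1-(3-methoxy-4-mesyloxyphenyl)-2-vinylpropane-1,3-diol | OC[C@@H](C=C)[C@H](O)c1ccc(OS(C)(=O)=O)c(OC)c1 | intermediate
9 | 4-benzyloxy-3-methoxybenzyl alcohol | COc1cc(CO)ccc1OCc1ccccc1 | starting material
10 | 4-benzyloxy-3-methoxybenzyl chloride | COc1cc(CCl)ccc1OCc1ccccc1 | intermediate
11 | dibutylstannylene acetal of 8 | CCCC[Sn]1(CCCC)OC[C@@H](C=C)[C@@H](c2ccc(OS(C)(=O)=O)c(OC)c2)O1 | intermediate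
12 | (1S,2R)-2-{[(4-benzyloxy-3-methoxybenzyl)oxy]methyl}-1-(3-methoxy-4-mesyloxyphenyl)but-3-en-1-ol | COc1cc(COC[C@@H](C=C)[C@H](O)c2ccc(OS(C)(=O)=O)c(OC)c2)ccc1OCc1ccccc1 | intermediate
13 | oxirane from the vinyl group of 12 (oxirane CH unassigned) | COc1cc(COC[C@@H](C2CO2)[C@H](O)c2ccc(OS(C)(=O)=O)c(OC)c2)ccc1OCc1ccccc1 | intermediate
14 | 2,3-trans-3-{[(4-benzyloxy-3-methoxybenzyl)oxy]methyl}-2-(3-methoxy-4-mesyloxyphenyl)tetrahydrofuran-4-ol (C4 unassigned) | OC1CO[C@H](c2ccc(OS(C)(=O)=O)c(OC)c2)[C@H]1COCc1ccc(OCc2ccccc2)c(OC)c1 | intermediate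
15 | (2S,3R)-3-{[(4-benzyloxy-3-methoxybenzyl)oxy]methyl}-2-(3-methoxy-4-mesyloxyphenyl)tetrahydrofuran-4-one | O=C1CO[C@H](c2ccc(OS(C)(=O)=O)c(OC)c2)[C@H]1COCc1ccc(OCc2ccccc2)c(OC)c1 | intermediate
16 | 1,5-biradical (C4 hydroxy radical, ring A benzylic α-oxy radical) | O[C]1CO[C@H](c2ccc(OS(C)(=O)=O)c(OC)c2)[C@H]1CO[CH]c1ccc(OCc2ccccc2)c(OC)c1 | intermediate
17 | (1S,2R,5R,6S)-2-(4-benzyloxy-3-methoxyphenyl)-6-(3-methoxy-4-mesyloxyphenyl)-3,7-dioxabicyclo[3.3.0]octan-1-ol | O[C@]12CO[C@H](c3ccc(OS(C)(=O)=O)c(OC)c3)[C@H]1CO[C@@H]2c1ccc(OCc2ccccc2)c(OC)c1 | intermediate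
18 | (2S,3R,4S)-4-(4-benzyloxy-3-methoxybenzyl)-3-(hydroxymethyl)-2-(3-methoxy-4-mesyloxyphenyl)tetrahydrofuran-4-ol | COc1cc(C[C@@]2(O)CO[C@H](c3ccc(OS(C)(=O)=O)c(OC)c3)[C@H]2CO)ccc1OCc1ccccc1 | intermediate
19 | bis(triethylsilyl) ether of 18 | COc1cc(C[C@@]2(O[Si](CC)(CC)CC)CO[C@H](c3ccc(OS(C)(=O)=O)c(OC)c3)[C@H]2CO[Si](CC)(CC)CC)ccc1OCc1ccccc1 | intermediate
20 | ring B phenol, bis-TES, ring A O-benzyl | COc1cc(C[C@@]2(O[Si](CC)(CC)CC)CO[C@H](c3ccc(O)c(OC)c3)[C@H]2CO[Si](CC)(CC)CC)ccc1OCc1ccccc1 | intermediate
21 | N-lithio-(S)-4-benzyl-2-oxazolidinone | [Li]N1[C@@H](Cc2ccccc2)COC1=O | intermediate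
22 | (S)-4-benzyl-3-(bromoacetyl)oxazolidin-2-one | O=C(CBr)N1[C@@H](Cc2ccccc2)COC1=O | intermediate
23 | ring B aryloxyacetyl imide, bis-TES | COc1cc(C[C@@]2(O[Si](CC)(CC)CC)CO[C@H](c3ccc(OCC(=O)N4[C@@H](Cc5ccccc5)COC4=O)c(OC)c3)[C@H]2CO[Si](CC)(CC)CC)ccc1OCc1ccccc1 | intermediate
24 | 4-benzyloxy-3-methoxybenzaldehyde | COc1cc(C=O)ccc1OCc1ccccc1 | starting material
25 | (Z)-dibutylboron enolate of 23 | COc1cc(C[C@@]2(O[Si](CC)(CC)CC)CO[C@H](c3ccc(O/C=C(\OB(CCCC)CCCC)N4[C@@H](Cc5ccccc5)COC4=O)c(OC)c3)[C@H]2CO[Si](CC)(CC)CC)ccc1OCc1ccccc1 | intermediate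
26 | dibutylboron aldolate of 27 | COc1cc(C[C@@]2(O[Si](CC)(CC)CC)CO[C@H](c3ccc(O[C@H](C(=O)N4[C@@H](Cc5ccccc5)COC4=O)[C@H](OB(CCCC)CCCC)c4ccc(OCc5ccccc5)c(OC)c4)c(OC)c3)[C@H]2CO[Si](CC)(CC)CC)ccc1OCc1ccccc1 | intermediate
27 | syn glycolate aldol imide (acyl chain 2S,3R) | COc1cc(C[C@@]2(O[Si](CC)(CC)CC)CO[C@H](c3ccc(O[C@H](C(=O)N4[C@@H](Cc5ccccc5)COC4=O)[C@H](O)c4ccc(OCc5ccccc5)c(OC)c4)c(OC)c3)[C@H]2CO[Si](CC)(CC)CC)ccc1OCc1ccccc1 | intermediate
28 | (7''R,8''R)-diol, bis-TES, di-O-benzyl | COc1cc(C[C@@]2(O[Si](CC)(CC)CC)CO[C@H](c3ccc(O[C@H](CO)[C@H](O)c4ccc(OCc5ccccc5)c(OC)c4)c(OC)c3)[C@H]2CO[Si](CC)(CC)CC)ccc1OCc1ccccc1 | intermediate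
29 | ring A, ring C di-O-benzyl ether of the target | COc1cc(C[C@@]2(O)CO[C@H](c3ccc(O[C@H](CO)[C@H](O)c4ccc(OCc5ccccc5)c(OC)c4)c(OC)c3)[C@H]2CO)ccc1OCc1ccccc1 | intermediate
30 | CNP0391650.2, (2S,3R,4S,7''R,8''R) | COc1cc(C[C@@]2(O)CO[C@H](c3ccc(O[C@H](CO)[C@H](O)c4ccc(O)c(OC)c4)c(OC)c3)[C@H]2CO)ccc1O | target

Total step count: 19.
Longest linear sequence: 16 steps (step 1 or 2, then 3, 4, 6–13 and 15–19).

Steps most likely to fail

Step 10. α-Cleavage and decarbonylation of the excited five-membered ketone may outrun the hydrogen transfer. Quenching of the excited carbonyl by the electron-rich ring A may do the same. The fallback sets out from 15 and returns at 18, and it sets C4 by steric approach control instead of by the tether.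
- Wittig methylenation (Ph3P=CH2, THF, −78 → 0 °C) would give the 4-methylenetetrahydrofuran F1.
- mCPBA should attack F1 from the face opposite the adjacent C3 arm and give the spiro-epoxide F2, with its oxygen trans to the arm.
- 4-Benzyloxy-3-methoxyphenylmagnesium bromide with catalytic CuI would open F2 at its CH2 terminus. This gives the tertiary alcohol F3, whose ring A benzyl carbon is cis to the arm.
- DDQ in wet CH2Cl2 would then remove the electron-rich benzyl ether from the arm, which is no longer needed, and give 18.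

Step 11. A 1,2-shift from the neighbouring tertiary carbinol into the benzylic cation may compete with hydride capture. Slow ionisation at C2 may also compete. The fallback sets out from 17 and returns at 18, and it avoids a free cation.
- Heterogeneous hydrogenolysis (H2, Pd(OH)2/C, EtOH) should first remove the O-benzyl group.
- It should then cleave the p-hydroxybenzylic C–O bond of ring A on the metal surface. This is the behaviour known for furofuran lignans, and it should give the ring A phenol F4.
- K2CO3 and BnBr in acetone would re-benzylate only the phenol and give 18.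

Step 8. Attack of the alkoxide at the inner oxirane carbon, which closes a four-membered ring, may erode the cyclisation. Base-induced loss of the mesylate may also do so. The fallback sets out from 12 and returns at 14, and it makes O1–C5 by vinyl transfer and C4–C5 by metathesis.
- [Ir(cod)Cl]2, Na2CO3 and vinyl acetate in toluene would give the vinyl ether F5.
- The second-generation Grubbs catalyst would close F5 to the 2,3-dihydrofuran F6.
- BH3·THF followed by NaBO3 would place the hydroxyl on C4, the carbon β to the ring oxygen, and give 14.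

Further compounds
F1 | step 10 | 2,3-trans-3-{[(4-benzyloxy-3-methoxybenzyl)oxy]methyl}-2-(3-methoxy-4-mesyloxyphenyl)-4-methylenetetrahydrofuran | C=C1CO[C@H](c2ccc(OS(C)(=O)=O)c(OC)c2)[C@H]1COCc1ccc(OCc2ccccc2)c(OC)c1
F2 | step 10 | spiro-epoxide at C4 (1,5-dioxaspiro[2.4]heptane, oxirane oxygen trans to the C3 arm) | C1O[C@@]12CO[C@H](c3ccc(OS(C)(=O)=O)c(OC)c3)[C@H]2COCc1ccc(OCc2ccccc2)c(OC)c1
F3 | step 10 | (4-benzyloxy-3-methoxybenzyl) ether of 18 at the primary oxygen | COc1cc(C[C@@]2(O)CO[C@H](c3ccc(OS(C)(=O)=O)c(OC)c3)[C@H]2COCc2ccc(OCc3ccccc3)c(OC)c2)ccc1OCc1ccccc1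
F4 | step 11 | ring A phenol corresponding to 18 | COc1cc(C[C@@]2(O)CO[C@H](c3ccc(OS(C)(=O)=O)c(OC)c3)[C@H]2CO)ccc1O
F5 | step 8 | O-vinyl ether of 12 | COc1cc(COC[C@@H](C=C)[C@H](OC=C)c2ccc(OS(C)(=O)=O)c(OC)c2)ccc1OCc1ccccc1
F6 | step 8 | 2,3-trans-3-{[(4-benzyloxy-3-methoxybenzyl)oxy]methyl}-2-(3-methoxy-4-mesyloxyphenyl)-2,3-dihydrofuran | C1=CO[C@H](c2ccc(OS(C)(=O)=O)c(OC)c2)[C@H]1COCc1ccc(OCc2ccccc2)c(OC)c1
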